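# Synthesis plan for CNP0230565.3 by anionic oxy-Cope ring expansion of a carvone-derived cyclohexenol

Atom labels C1–C15 follow germacrane numbering of the target and are kept for every intermediate, including the cyclohexene compounds 1–10. The ring is C1–C10, the lactone carbons are C11–C13, C14 is the methyl on C10 and C15 the methyl on C4. Systematic names carry their own locants.

## The problem

The target is a germacranolide: a ten-membered carbocycle with a cis-fused α-methylene-γ-butyrolactone across C6/C7 (H6 and H7 cis), a tiglate on C8, a free allylic hydroxyl on C5 and a cross-conjugated 1(10)Z,3Z-dien-2-one. A ten-membered ring with two Z trisubstituted olefins is a poor candidate for end-to-end closure, so it is best made by reorganising a smaller ring. The four contiguous stereocenters are 5S, 6R, 7R and 8S. Once C6 is a ketone, the C5 oxygen can direct its reduction by chelation, and the ring conformation together with C8 can direct bond formation at C7. Nothing in the ring fixes C5 and C8 themselves, so their absolute configuration must come from outside. The α-methylene lactone is a Michael acceptor, the γ-hydroxy dienone is labile to base, and the tiglate tolerates neither strong base nor hydride. These groups must therefore appear late, and the last steps must be neutral or only mildly Lewis acidic. The enabling feature is that C1–C6 with C15 on C4 and the three-carbon unit C10/C9/C14 on C1 are the ten carbons of carvone. With an alkenyl group C7=C8 and a hydroxyl on C6, the array C9=C10–C1–C6(O)–C7=C8 is a 3-hydroxy-1,5-diene whose central bond is the ring bond C1–C6. A [3,3] shift then forms C8–C9, opens the six-membered ring into the ten-membered ring and leaves a C6 enolate at which C7–C11 can be made. The carvone stereocenter C1 and the carbinol C6 are consumed in this step after they have fixed C5 and C8.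

## Retrosynthesis

**Target 22 to skipped diene 20.** The last bonds cut are the SEM acetal on O5 (22 from 21) and the C2 carbonyl oxygen (21 from 20). A C2 ketone present earlier would make the enolate chemistry at C7 and C11 and the hydride reduction at C6 unselective, so C2 stays a methylene until the end. Its two hydrogens are doubly allylic and the weakest C–H bonds in 20. The forward oxidation must deliver oxygen at the carbon that loses hydrogen so that both Z olefins stay in place. The SEM ether keeps the C5 carbinol from being oxidised in that step and is then removed without base.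

**Tiglate 20 to lactone 15.** The C8 ester is cut to alcohol 19 and tiglic acid, 19 comes from PMB ether 18 by oxidative cleavage, and the C11=C13 bond of 18 is cut back to lactone 15. The order is dictated by compatibility. The methylenation needs a lactone enolate, which a tiglate would not survive, and the PMB ether is removed by an oxidant that leaves the SEM ether and the acrylate unit alone. The precursor 15 has neither Michael acceptor nor ester side chain.

**Lactone 15 to keto ester 13.** Cutting the C12–O bond and the C6–H bond leads to the C6 ketone 13 with a methyl acetate arm on C7. A ketone at C6 is what the ring expansion delivers, and it sits next to the C5 acetal oxygen. The forward reduction is asked to give the 5,6-anti arrangement (6R) under chelation control, after which the cis-fused lactone closes without further activation.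

**Keto ester 13 to cyclohexenol 10 and methyl bromoacetate 11.** This is the strategic cut: C7–C11 and C8–C9 are broken and C1–C6 is re-formed. It removes the medium ring, the C7 and C8 stereocenters and the Z C1=C10 olefin in one operation and leaves a cyclohexene with three stereocenters. Disconnections of other ring bonds would demand a macrocyclisation. The forward step needs the alkenyl and isopropenyl groups cis on the six-membered ring, an E enol ether so that the C8 oxygen is equatorial in the chair transition state, and a free tertiary hydroxyl. The C5 oxygen must carry a group that neither migrates to the alkoxide nor is lost under KH, and that can chelate later; the SEM acetal meets these demands. The C8 oxygen carries a PMB group because it has to be removed oxidatively before the tiglate is attached.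

**Enol ether 10 to aldehyde 8.** The C8–O bond is cut to E vinyl iodide 9 and 4-methoxybenzyl alcohol, and the C7=C8 bond of 9 is cut to aldehyde 8 and iodoform. An alkoxymethylene Wittig reaction would save a step but gives mixtures of enol ether isomers, and the C8 configuration of the key step depends on that geometry. Addition of an (E)-2-alkoxyvinyl anion to a C6 ketone was rejected because such anions lose alkoxide readily and the required ketone is not accessible with the correct C5 configuration. The two-step sequence is E-selective in its first step and stereoretentive in its second.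

**Aldehyde 8 to α-hydroxy aldehyde 4.** The SEM ether is cut to diol 7, the aldehyde of 7 is traced to triol 6, and 6 comes from keto aldehyde 4 by reduction of both carbonyls. The detour through the primary alcohol has a stereochemical reason. External hydride would attack the C5 ketone anti to the pseudo-axial C7 substituent and give the 5-epimer. A hydroxyl on C7 binds boron on the isopropenyl face and delivers hydride to C5 from that face, which gives the required cis relationship of the C5 and C6 oxygens.

**α-Hydroxy aldehyde 4 to carvone 1 and ethyl formate 2.** The C6–O bond is cut to the chelated enol 3, and C6–C7 is cut to (S)-carvone and ethyl formate. The enantiomer of carvone is fixed by the relay described above: with the E enol ether and the preferred chair, the S configuration at the isopropenyl carbon leads to 8S. The forward steps ask only that the oxidant approach C6 anti to the neighbouring isopropenyl group.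

## Roads not taken

**Alternative 1: enolate [2,3]-Wittig ring contraction.** The cut is C6–C7 together with the lactone C–O bond. In the forward sense LiN(SiMe3)2 would form the C6 enolate of a thirteen-membered ring in which an O–C13 ether link stands in for C6–C7. The [2,3] shift would form C6–C7, break O–C13, create C11=C13 and contract the ring to the carbocycle, and the C6 alkoxide would close the lactone to give A1.
- **Merits.** The α-methylene lactone arrives in the ring-forming step and the C2 oxygen is carried from the start. In both respects this road is better than the chosen plan, which needs a separate methylenation and a late C–H oxidation.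
- **Weak points.** The thirteen-membered ring must first be closed by a macrocyclisation. The C6/C7 relationship is set in a macrocyclic transition state whose folding is hard to predict. A1 also has the oxidation levels at C2 and C5 reversed relative to the target, so a controlled reduction at C5 and an oxidation at C2 remain.
- **Comparison.** The chosen plan forms the ring from a six-membered terpene without high dilution and sets C8 by relay from the chiral pool.

**Alternative 2: acetylenic oxy-Cope ring expansion.** The cut is C9–C10. A quinic-acid-derived cyclohexenol carrying a propynyl and a vinyl group would rearrange as its potassium alkoxide, forming C9–C10 and breaking C2–C7, and protonation of the allenolate at C1 would give the dienone A2.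
- **Merits.** The cross-conjugated dienone comes directly out of the ring expansion. This is better than the chosen plan at C2, where a methylene has to be oxidised late, and the C5/C6 oxygens come from the chiral pool.
- **Weak points.** A2 has C7=C8 as a bare E olefin. The C11–C13 unit, the C8 oxygen and both stereocenters would have to be added to a ring that already holds the base- and nucleophile-sensitive dienone. The geometry of protonation at C1 is not assured, and quinic acid needs several deoxygenation and methylation steps.
- **Comparison.** The chosen plan creates C7 and C8 in the ring-forming step.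

**Alternative 3: SmI2 ketyl–butenolide macrocyclisation.** The cut is C7–C8. SmI2 would reduce a C8 aldehyde to a ketyl that adds to C7 of a 3-(acetoxymethyl)butenolide, closing the ten-membered ring, and the samarium enolate would expel acetate to give A3.
- **Merits.** The plan is convergent and delivers the methylene lactone, the free C8 hydroxyl and the C2 oxygen at once, so its endgame is shorter than that of the chosen plan.
- **Weak points.** It closes a ten-membered ring directly against entropy and transannular strain. Pinacol coupling, simple reduction of the aldehyde and premature loss of the allylic acetate compete. C7 and C8 are set by the conformation of an open chain, and that chain, with two Z trisubstituted olefins and three stereocenters, needs a long linear synthesis.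
- **Comparison.** The chosen plan replaces the cyclisation by a unimolecular reorganisation of a pre-formed ring, with its stereocenters drawn from carvone.

Key step: step 8

## Route

Remark: 3 is written as the chelated Z enol of the β-keto aldehyde; both tautomers are one compound.
Remark: 16 and 17 are mixtures at C11; that center becomes trigonal in the same step.

Step 1
Reactants: 1 (S)-(+)-carvone; 2 ethyl formate
Product: 3 (5R,6Z)-6-(hydroxymethylidene)-2-methyl-5-(prop-1-en-2-yl)cyclohex-2-en-1-one
Conditions: NaH, HCO2Et, cat. EtOH, THF, 0 °C to rt; then aq. HCl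
Reagents that add atoms: ethyl formate (2), CCOC=O
Why: Crossed Claisen formylation at the only enolisable α-methylene (C6); the sodium salt of the chelated β-keto aldehyde is the thermodynamic sink, and the stereocenter C1, which is β to the carbonyl, is not touched.

Step 2
Reactants: 3 (5R,6Z)-6-(hydroxymethylidene)-2-methyl-5-(prop-1-en-2-yl)cyclohex-2-en-1-one
Product: 4 (1S,6R)-1-hydroxy-3-methyl-2-oxo-6-(prop-1-en-2-yl)cyclohex-3-ene-1-carbaldehyde
Conditions: dimethyldioxirane, acetone/CH2Cl2, −78 to 0 °C
Reagents that add atoms: dimethyldioxirane, CC1(C)OO1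
Why: Electrophilic epoxidation of the enol double bond and collapse of the hydroxy epoxide (α-hydroxylation of a 1,3-dicarbonyl compound); the oxidant should approach C6 anti to the neighbouring isopropenyl group, placing the hydroxyl trans and the formyl carbon cis to it, and the neutral medium avoids retro-Claisen loss of the formyl group.

Step 3
Reactants: 4 (1S,6R)-1-hydroxy-3-methyl-2-oxo-6-(prop-1-en-2-yl)cyclohex-3-ene-1-carbaldehyde
Product: 6 (1S,2S,6R)-1-(hydroxymethyl)-3-methyl-6-(prop-1-en-2-yl)cyclohex-3-ene-1,2-diol, via keto diol 5 (not isolated)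
Conditions: Me4NBH(OAc)3, MeCN/AcOH, −30 to 0 °C
Reagents that add atoms: none
Why: Triacetoxyborohydride reduces the aldehyde first; the new primary hydroxyl then binds boron and delivers hydride to C5 through a six-membered transition state (Evans–Saksena directed reduction), and because C7 lies on the isopropenyl face the C5 hydroxyl should end up cis to the tertiary hydroxyl (5S), the epimer that external hydride would not give.

Step 4
Reactants: 6 (1S,2S,6R)-1-(hydroxymethyl)-3-methyl-6-(prop-1-en-2-yl)cyclohex-3-ene-1,2-diol
Product: 7 (1R,2S,6R)-1,2-dihydroxy-3-methyl-6-(prop-1-en-2-yl)cyclohex-3-ene-1-carbaldehyde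
Conditions: TEMPO (cat.), N-chlorosuccinimide, Bu4NCl (cat.), CH2Cl2/aq. NaHCO3, 0 °C
Reagents that add atoms: none
Why: Oxoammonium (TEMPO) oxidation is strongly biased toward primary over secondary and tertiary alcohols, and N-chlorosuccinimide as terminal oxidant does not cleave 1,2-diols; the aldehyde has no α-hydrogen and is carried on cold and at once.

Step 5
Reactants: 7 (1R,2S,6R)-1,2-dihydroxy-3-methyl-6-(prop-1-en-2-yl)cyclohex-3-ene-1-carbaldehyde
Product: 8 (1R,2S,6R)-1-hydroxy-3-methyl-6-(prop-1-en-2-yl)-2-{[2-(trimethylsilyl)ethoxy]methoxy}cyclohex-3-ene-1-carbaldehyde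
Conditions: SEMCl, i-Pr2NEt, Bu4NI (cat.), CH2Cl2, 0 °C to rt
Reagents that add atoms: 2-(trimethylsilyl)ethoxymethyl chloride, C[Si](C)(C)CCOCCl
Why: Alkylation of the secondary allylic hydroxyl by the chloromethyl ether under amine base (SEM ether formation); the tertiary hydroxyl between two substituted ring carbons is too hindered to react and stays free for the key step.

Step 6
Reactants: 8 (1R,2S,6R)-1-hydroxy-3-methyl-6-(prop-1-en-2-yl)-2-{[2-(trimethylsilyl)ethoxy]methoxy}cyclohex-3-ene-1-carbaldehyde
Product: 9 (1S,2S,6R)-1-[(E)-2-iodoethenyl]-3-methyl-6-(prop-1-en-2-yl)-2-{[2-(trimethylsilyl)ethoxy]methoxy}cyclohex-3-en-1-ol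
Conditions: CrCl2, CHI3, THF, 0 °C to rt
Reagents that add atoms: iodoform, IC(I)I
Why: Takai iodo-olefination; the geminal dichromium reagent formed from CHI3 and CrCl2 adds only to the aldehyde and gives the E vinyl iodide, with selectivity highest for hindered aldehydes, and the free tertiary hydroxyl and the SEM ether are tolerated.

Step 7
Reactants: 9 (1S,2S,6R)-1-[(E)-2-iodoethenyl]-3-methyl-6-(prop-1-en-2-yl)-2-{[2-(trimethylsilyl)ethoxy]methoxy}cyclohex-3-en-1-ol
Product: 10 (1S,2S,6R)-1-{(E)-2-[(4-methoxyphenyl)methoxy]ethenyl}-3-methyl-6-(prop-1-en-2-yl)-2-{[2-(trimethylsilyl)ethoxy]methoxy}cyclohex-3-en-1-ol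
Conditions: CuI (cat.), 3,4,7,8-tetramethyl-1,10-phenanthroline, Cs2CO3, 4-MeOC6H4CH2OH, toluene, 80 °C
Reagents that add atoms: 4-methoxybenzyl alcohol, COc1ccc(CO)cc1
Why: Copper-catalysed Ullmann-type C–O coupling of a vinyl iodide with a primary alcohol, which retains olefin geometry, so the E iodide should give the E enol ether; carbonate is too weak a base to ionise the tertiary alcohol, so no premature rearrangement is expected.

Step 8
Reactants: 10 (1S,2S,6R)-1-{(E)-2-[(4-methoxyphenyl)methoxy]ethenyl}-3-methyl-6-(prop-1-en-2-yl)-2-{[2-(trimethylsilyl)ethoxy]methoxy}cyclohex-3-en-1-ol; 11 methyl bromoacetate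
Product: 13 methyl 2-[(1R,2S,4Z,7Z,9S)-2-[(4-methoxyphenyl)methoxy]-4,8-dimethyl-10-oxo-9-{[2-(trimethylsilyl)ethoxy]methoxy}cyclodeca-4,7-dien-1-yl]acetate, via potassium enolate 12 (not isolated)
Conditions: KH, 18-crown-6, THF, 0 °C to rt; then BrCH2CO2Me, −78 °C; aq. NH4Cl
Reagents that add atoms: methyl bromoacetate (11), COC(=O)CBr
Why: KH with 18-crown-6 gives a weakly paired tertiary alkoxide, and the 3-oxido-1,5-diene C9=C10–C1–C6–C7=C8 undergoes the [3,3] sigmatropic shift (anionic oxy-Cope rearrangement); the closest known class is the ring expansion of cis-1-alkenyl-2-isopropenylcyclohexanols to cyclodec-5-enones with alkylation of the enolate in the same flask. The ten-membered ring is not closed end to end but arises by ring expansion: C8–C9 forms inside a six-membered chair transition state while the ring bond C1–C6 breaks, so no high dilution is needed. Because isopropenyl and alkenyl are cis, one ring bond is axial and one equatorial in that chair; chair A, with C2 axial on C1 and the oxido group axial on C6, should be preferred over chair B, in which C5 with its SEM ether would be axial on C6 and 1,3-diaxial to the C14 methyl on C10. Chair A gives the Z C1=C10 olefin, since the axial C2 ends cis to C9, and the E enol ether keeps the PMB-oxy group equatorial on C8, so C9 bonds to the face of C8 that gives 8S; chirality is relayed from C6 and C1 to C8 while both old centers become trigonal. Chair B would give the E olefin together with 8R, so olefin geometry and C8 configuration are coupled and the minor pathway leads to a separable diastereomer. The shift delivers the C6=C7 potassium enolate regiospecifically, and at −78 °C methyl bromoacetate should attack C7 on the outer face, the inner face being covered by the C1=C10 olefin across the ring, which gives 7R. The step needs Z over E, C- over O-alkylation and trapping faster than loss of the C8 alkoxide from the enolate; the C8–O bond lies near the enolate plane in the conformation that is formed, and the cold addition of a soft, SN2-active electrophile serves the other two.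

Step 9
Reactants: 13 methyl 2-[(1R,2S,4Z,7Z,9S)-2-[(4-methoxyphenyl)methoxy]-4,8-dimethyl-10-oxo-9-{[2-(trimethylsilyl)ethoxy]methoxy}cyclodeca-4,7-dien-1-yl]acetate
Product: 15 (1(10)Z,3Z,5S,6R,7R,8S)-8-[(4-methoxyphenyl)methoxy]-5-{[2-(trimethylsilyl)ethoxy]methoxy}-13-norgermacra-1(10),3-dien-12,6-olide, via hydroxy ester 14 (not isolated)
Conditions: Zn(BH4)2, Et2O, −30 to 0 °C; aq. NH4Cl; then PPTS (cat.), CH2Cl2, rt
Reagents that add atoms: none
Why: Zn(BH4)2 chelates the C6 carbonyl and the C5 acetal oxygen and delivers hydride from the side of the C5 hydrogen (Cram chelate model), which should give the 5,6-anti arrangement, 6R; the new hydroxyl is then placed to close the cis-fused γ-lactone on the C7 acetate arm by acyl substitution, and the methyl ester is not reduced by this reagent.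

Step 10
Reactants: 15 (1(10)Z,3Z,5S,6R,7R,8S)-8-[(4-methoxyphenyl)methoxy]-5-{[2-(trimethylsilyl)ethoxy]methoxy}-13-norgermacra-1(10),3-dien-12,6-olide
Product: 18 (1(10)Z,3Z,5S,6R,7R,8S)-8-[(4-methoxyphenyl)methoxy]-5-{[2-(trimethylsilyl)ethoxy]methoxy}germacra-1(10),3,11(13)-trien-12,6-olide, via Mannich base 16 (not isolated), via ammonium iodide 17 (not isolated)
Conditions: LiN(i-Pr)2, THF, −78 °C; Me2N=CH2+ I−, −78 °C to rt; MeI, MeOH, rt; aq. NaHCO3, CH2Cl2
Reagents that add atoms: Eschenmoser's salt, C=[N+](C)C.[I-]
Why: Mannich reaction of the lactone enolate with Eschenmoser's salt, quaternisation and Hofmann-type elimination (standard α-methylenation of γ-lactones); C11 becomes trigonal, and C7 is not acidic under these conditions, so the ring fusion is kept.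

Step 11
Reactants: 18 (1(10)Z,3Z,5S,6R,7R,8S)-8-[(4-methoxyphenyl)methoxy]-5-{[2-(trimethylsilyl)ethoxy]methoxy}germacra-1(10),3,11(13)-trien-12,6-olide
Product: 19 (1(10)Z,3Z,5S,6R,7R,8S)-8-hydroxy-5-{[2-(trimethylsilyl)ethoxy]methoxy}germacra-1(10),3,11(13)-trien-12,6-olide
Conditions: DDQ, CH2Cl2/pH 7 buffer, 0 °C
Reagents that add atoms: none
Why: Oxidative cleavage of the p-methoxybenzyl ether by DDQ (electron transfer from the electron-rich arene, hydrolysis of the oxocarbenium ion); the SEM ether, the lactone and the non-aromatic olefins should be inert in the buffered medium.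

Step 12
Reactants: 19 (1(10)Z,3Z,5S,6R,7R,8S)-8-hydroxy-5-{[2-(trimethylsilyl)ethoxy]methoxy}germacra-1(10),3,11(13)-trien-12,6-olide
Product: 20 (1(10)Z,3Z,5S,6R,7R,8S)-8-{[(2E)-2-methylbut-2-enoyl]oxy}-5-{[2-(trimethylsilyl)ethoxy]methoxy}germacra-1(10),3,11(13)-trien-12,6-olide
Conditions: tiglic acid, 2,4,6-Cl3C6H2COCl, Et3N, toluene, rt; then 19, DMAP, rt
Reagents that add atoms: tiglic acid, C/C=C(\C)C(=O)O
Why: Yamaguchi esterification; DMAP attacks the mixed anhydride at the less hindered tigloyl carbonyl and the acylpyridinium ion acylates the hindered secondary C8 hydroxyl, and tiglate is the stable E isomer so no geometry can be lost.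

Step 13
Reactants: 20 (1(10)Z,3Z,5S,6R,7R,8S)-8-{[(2E)-2-methylbut-2-enoyl]oxy}-5-{[2-(trimethylsilyl)ethoxy]methoxy}germacra-1(10),3,11(13)-trien-12,6-olide
Product: 21 (1(10)Z,3Z,5S,6R,7R,8S)-8-{[(2E)-2-methylbut-2-enoyl]oxy}-2-oxo-5-{[2-(trimethylsilyl)ethoxy]methoxy}germacra-1(10),3,11(13)-trien-12,6-olide
Conditions: CrO3, 3,5-dimethylpyrazole, CH2Cl2, −20 °C
Reagents that add atoms: chromium trioxide, O=[Cr](=O)=O
Why: Allylic oxidation by the CrO3–3,5-dimethylpyrazole complex; the doubly allylic C2–H bonds are the weakest in the molecule, and oxidation of a 1,4-diene to the cross-conjugated dienone is the known outcome for 1,4-cyclohexadienes; C2 is not a stereocenter and both Z olefins stay in place if oxygen enters at the carbon that loses hydrogen.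

Step 14
Reactants: 21 (1(10)Z,3Z,5S,6R,7R,8S)-8-{[(2E)-2-methylbut-2-enoyl]oxy}-2-oxo-5-{[2-(trimethylsilyl)ethoxy]methoxy}germacra-1(10),3,11(13)-trien-12,6-olide
Product: 22 (1(10)Z,3Z,5S,6R,7R,8S)-5-hydroxy-8-{[(2E)-2-methylbut-2-enoyl]oxy}-2-oxogermacra-1(10),3,11(13)-trien-12,6-olide (CNP0230565.3)
Conditions: MgBr2·OEt2, MeNO2/Et2O, rt; aq. work-up
Reagents that add atoms: none
Why: Lewis-acid cleavage of the SEM acetal by MgBr2 (coordination of both acetal oxygens, bromide attack at the O–CH2–O carbon); the medium is neither basic nor protic-acidic, so the α-methylene lactone, the tiglate and the γ-hydroxy dienone should survive.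

## Compound list

1 | (S)-(+)-carvone, (5S)-2-methyl-5-(prop-1-en-2-yl)cyclohex-2-en-1-one | CC(=C)[C@H]1CC=C(C)C(=O)C1 | starting material
2 | ethyl formate | CCOC=O | starting material
3 | (5R,6Z)-6-(hydroxymethylidene)-2-methyl-5-(prop-1-en-2-yl)cyclohex-2-en-1-one (chelated enol of 6-formylcarvone) | CC(=C)[C@H]1CC=C(C)C(=O)/C1=C\O | intermediate
4 | (1S,6R)-1-hydroxy-3-methyl-2-oxo-6-(prop-1-en-2-yl)cyclohex-3-ene-1-carbaldehyde (hydroxyl trans to isopropenyl) | CC(=C)[C@H]1CC=C(C)C(=O)[C@@]1(O)C=O | intermediate
5 | (5R,6S)-6-hydroxy-6-(hydroxymethyl)-2-methyl-5-(prop-1-en-2-yl)cyclohex-2-en-1-one (keto diol, formed and consumed in step 3) | CC(=C)[C@H]1CC=C(C)C(=O)[C@@]1(O)CO | intermediate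
6 | (1S,2S,6R)-1-(hydroxymethyl)-3-methyl-6-(prop-1-en-2-yl)cyclohex-3-ene-1,2-diol (ring hydroxyls cis, both trans to isopropenyl) | CC(=C)[C@H]1CC=C(C)[C@H](O)[C@@]1(O)CO | intermediate
7 | (1R,2S,6R)-1,2-dihydroxy-3-methyl-6-(prop-1-en-2-yl)cyclohex-3-ene-1-carbaldehyde | CC(=C)[C@H]1CC=C(C)[C@H](O)[C@@]1(O)C=O | intermediate
8 | (1R,2S,6R)-1-hydroxy-3-methyl-6-(prop-1-en-2-yl)-2-{[2-(trimethylsilyl)ethoxy]methoxy}cyclohex-3-ene-1-carbaldehyde | CC(=C)[C@H]1CC=C(C)[C@H](OCOCC[Si](C)(C)C)[C@@]1(O)C=O | intermediate
9 | (1S,2S,6R)-1-[(E)-2-iodoethenyl]-3-methyl-6-(prop-1-en-2-yl)-2-{[2-(trimethylsilyl)ethoxy]methoxy}cyclohex-3-en-1-ol | CC(=C)[C@H]1CC=C(C)[C@H](OCOCC[Si](C)(C)C)[C@@]1(O)/C=C/I | intermediate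
10 | (1S,2S,6R)-1-{(E)-2-[(4-methoxyphenyl)methoxy]ethenyl}-3-methyl-6-(prop-1-en-2-yl)-2-{[2-(trimethylsilyl)ethoxy]methoxy}cyclohex-3-en-1-ol (alkenyl cis to isopropenyl) | CC(=C)[C@H]1CC=C(C)[C@H](OCOCC[Si](C)(C)C)[C@@]1(O)/C=C/OCc1ccc(OC)cc1 | intermediate
11 | methyl bromoacetate | COC(=O)CBr | starting material
12 | potassium (1Z,3S,5Z,8Z,10S)-3-[(4-methoxyphenyl)methoxy]-5,9-dimethyl-10-{[2-(trimethylsilyl)ethoxy]methoxy}cyclodeca-1,5,8-trien-1-olate (C6=C7 enolate, formed and consumed in step 8) | [K+].[O-]/C1=C\[C@@H](OCc2ccc(OC)cc2)C/C(C)=C\C/C=C(/C)[C@@H]1OCOCC[Si](C)(C)C | intermediate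
13 | methyl 2-[(1R,2S,4Z,7Z,9S)-2-[(4-methoxyphenyl)methoxy]-4,8-dimethyl-10-oxo-9-{[2-(trimethylsilyl)ethoxy]methoxy}cyclodeca-4,7-dien-1-yl]acetate | O=C2[C@H](CC(=O)OC)[C@@H](OCc1ccc(OC)cc1)C/C(C)=C\C/C=C(/C)[C@@H]2OCOCC[Si](C)(C)C | intermediate
14 | methyl 2-[(1S,2S,4Z,7Z,9S,10R)-10-hydroxy-2-[(4-methoxyphenyl)methoxy]-4,8-dimethyl-9-{[2-(trimethylsilyl)ethoxy]methoxy}cyclodeca-4,7-dien-1-yl]acetate (formed and consumed in step 9) | O[C@@H]2[C@H](CC(=O)OC)[C@@H](OCc1ccc(OC)cc1)C/C(C)=C\C/C=C(/C)[C@@H]2OCOCC[Si](C)(C)C | intermediate
15 | (1(10)Z,3Z,5S,6R,7R,8S)-8-[(4-methoxyphenyl)methoxy]-5-{[2-(trimethylsilyl)ethoxy]methoxy}-13-norgermacra-1(10),3-dien-12,6-olide (cis-fused γ-lactone, C11 is CH2) | C1C(=O)O[C@@H]2[C@H]1[C@@H](OCc3ccc(OC)cc3)C/C(C)=C\C/C=C(/C)[C@@H]2OCOCC[Si](C)(C)C | intermediate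
16 | (1(10)Z,3Z,5S,6R,7R,8S)-13-(dimethylamino)-8-[(4-methoxyphenyl)methoxy]-5-{[2-(trimethylsilyl)ethoxy]methoxy}germacra-1(10),3-dien-12,6-olide (C11 epimers, formed and consumed in step 10) | CN(C)CC1C(=O)O[C@@H]2[C@H]1[C@@H](OCc3ccc(OC)cc3)C/C(C)=C\C/C=C(/C)[C@@H]2OCOCC[Si](C)(C)C | intermediate
17 | trimethylammonium iodide of 16 (C11 epimers, formed and consumed in step 10) | C[N+](C)(C)CC1C(=O)O[C@@H]2[C@H]1[C@@H](OCc3ccc(OC)cc3)C/C(C)=C\C/C=C(/C)[C@@H]2OCOCC[Si](C)(C)C.[I-] | intermediate
18 | (1(10)Z,3Z,5S,6R,7R,8S)-8-[(4-methoxyphenyl)methoxy]-5-{[2-(trimethylsilyl)ethoxy]methoxy}germacra-1(10),3,11(13)-trien-12,6-olide | C=C1C(=O)O[C@@H]2[C@H]1[C@@H](OCc3ccc(OC)cc3)C/C(C)=C\C/C=C(/C)[C@@H]2OCOCC[Si](C)(C)C | intermediate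
19 | (1(10)Z,3Z,5S,6R,7R,8S)-8-hydroxy-5-{[2-(trimethylsilyl)ethoxy]methoxy}germacra-1(10),3,11(13)-trien-12,6-olide | C=C1C(=O)O[C@@H]2[C@H]1[C@@H](O)C/C(C)=C\C/C=C(/C)[C@@H]2OCOCC[Si](C)(C)C | intermediate
20 | (1(10)Z,3Z,5S,6R,7R,8S)-8-{[(2E)-2-methylbut-2-enoyl]oxy}-5-{[2-(trimethylsilyl)ethoxy]methoxy}germacra-1(10),3,11(13)-trien-12,6-olide | C=C1C(=O)O[C@@H]2[C@H]1[C@@H](OC(=O)/C(C)=C/C)C/C(C)=C\C/C=C(/C)[C@@H]2OCOCC[Si](C)(C)C | intermediate
21 | (1(10)Z,3Z,5S,6R,7R,8S)-8-{[(2E)-2-methylbut-2-enoyl]oxy}-2-oxo-5-{[2-(trimethylsilyl)ethoxy]methoxy}germacra-1(10),3,11(13)-trien-12,6-olide | C=C1C(=O)O[C@@H]2[C@H]1[C@@H](OC(=O)/C(C)=C/C)C/C(C)=C\C(=O)/C=C(/C)[C@@H]2OCOCC[Si](C)(C)C | intermediate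
22 | (1(10)Z,3Z,5S,6R,7R,8S)-5-hydroxy-8-{[(2E)-2-methylbut-2-enoyl]oxy}-2-oxogermacra-1(10),3,11(13)-trien-12,6-olide (CNP0230565.3) | C=C1C(=O)O[C@@H]2[C@H]1[C@@H](OC(=O)/C(C)=C/C)C/C(C)=C\C(=O)/C=C(/C)[C@@H]2O | target

## Step count and least certain steps

Total step count: 14. Longest linear sequence: 14 steps from (S)-carvone 1.

**Step 8 (key step).** Three processes can erode it. Rearrangement through chair B lowers the share of the Z olefin and, because the two are coupled, of the 8S configuration. The potassium enolate can lose the C8 alkoxide by β-elimination while the rearrangement is run at room temperature. Bromoacetate can alkylate at oxygen or simply protonate the enolate. Fallback: setting out from 10, the rearrangement is run as before but the enolate is quenched with Me3SiCl and Et3N to give the trimethylsilyl enol ether F1, which is purified. MeLi in THF then regenerates the enolate as its lithium salt, which is alkylated with 11 in the presence of DMPU, coming back to the route at 13. This separates the sigmatropic step from the C–C bond formation and replaces the crown-separated potassium enolate by a tighter lithium enolate.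

**Step 13.** Oxygen may be delivered at a terminus of the pentadienyl system (C10 or C4) with transposition of an olefin, or hydrogen may be abstracted at C5 or C9 instead of C2. Fallback: setting out from 20, a Schenck ene reaction with singlet oxygen (O2, light, tetraphenylporphyrin) removes a doubly allylic hydrogen and gives the tertiary allylic hydroperoxide F2, which PPh3 reduces to the tertiary dienol F3. Oxidative 1,3-transposition with pyridinium chlorochromate (Babler–Dauben oxidation) then moves oxygen to C2 and restores the C1=C10 olefin, coming back at 21. The regioisomer with oxygen on C4 would converge on the same dienone. The geometry of the re-formed olefin is the open point of this sequence.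

**Step 2.** The α-hydroxy β-keto aldehyde can lose its formyl group by retro-Claisen cleavage, and facial selectivity at C6 may be incomplete. Fallback: setting out from 1, the lithium enolate (LiN(i-Pr)2) is hydroxymethylated with monomeric formaldehyde to (5S,6S)-6-(hydroxymethyl)carvone F4, which is silylated to the tert-butyldimethylsilyl ether F5. Enolisation toward C6 and trapping with Me3SiCl gives the silyl dienol ether F6, and Rubottom oxidation with mCPBA anti to isopropenyl gives the tertiary α-hydroxy ketone F7. Bu4NF then releases keto diol 5, which is reduced as in step 3, coming back at 6. No formyl ketone is involved.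

**Step 4.** The secondary allylic alcohol may be oxidised as well, and the dihydroxy aldehyde may undergo retro-aldol ring opening or α-ketol rearrangement before it is protected. Fallback: setting out from 6, the primary hydroxyl is silylated selectively with Et3SiCl to the triethylsilyl ether F8, and the secondary hydroxyl is converted to the SEM ether F9. Swern conditions, which oxidise a primary triethylsilyl ether directly to the aldehyde, then lead back to 8 without a free β-hydroxy aldehyde.

**Step 9.** The conformation of the ten-membered ring may override the chelate, so that hydride enters from the other face. Fallback: setting out from 13, a non-chelating hydride is used to give the 6-epimeric hydroxy ester F10, which is saponified with LiOH to the hydroxy acid F11. Mitsunobu lactonisation (PPh3, diisopropyl azodicarboxylate) then closes the lactone with inversion at C6, coming back at 15.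

## Further compounds

F1 | step 8 | trimethylsilyl enol ether of the ring-expanded ketone, (1Z,3S,5Z,8Z,10S)-3-[(4-methoxyphenyl)methoxy]-5,9-dimethyl-10-{[2-(trimethylsilyl)ethoxy]methoxy}-1-(trimethylsilyloxy)cyclodeca-1,5,8-triene | C[Si](C)(C)O/C1=C\[C@@H](OCc2ccc(OC)cc2)C/C(C)=C\C/C=C(/C)[C@@H]1OCOCC[Si](C)(C)C
F2 | step 13 | C10 tertiary hydroperoxide of 20 with the olefin moved to C1=C2 (C10 configuration and C1=C2 geometry open, both erased later) | C=C1C(=O)O[C@@H]2[C@H]1[C@@H](OC(=O)/C(C)=C/C)CC(C)(OO)C=C/C=C(/C)[C@@H]2OCOCC[Si](C)(C)C
F3 | step 13 | C10 tertiary alcohol from F2 (C10 configuration and C1=C2 geometry open, both erased later) | C=C1C(=O)O[C@@H]2[C@H]1[C@@H](OC(=O)/C(C)=C/C)CC(C)(O)C=C/C=C(/C)[C@@H]2OCOCC[Si](C)(C)C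
F4 | step 2 | (5S,6S)-6-(hydroxymethyl)-2-methyl-5-(prop-1-en-2-yl)cyclohex-2-en-1-one (hydroxymethyl trans to isopropenyl) | CC(=C)[C@H]1CC=C(C)C(=O)[C@@H]1CO
F5 | step 2 | tert-butyldimethylsilyl ether of F4 | CC(=C)[C@H]1CC=C(C)C(=O)[C@@H]1CO[Si](C)(C)C(C)(C)C
F6 | step 2 | trimethylsilyl dienol ether of F5 (C5=C6 enol ether) | CC(=C)[C@H]1CC=C(C)C(O[Si](C)(C)C)=C1CO[Si](C)(C)C(C)(C)C
F7 | step 2 | (5R,6S)-6-{[tert-butyl(dimethyl)silyl]oxymethyl}-6-hydroxy-2-methyl-5-(prop-1-en-2-yl)cyclohex-2-en-1-one | CC(=C)[C@H]1CC=C(C)C(=O)[C@@]1(O)CO[Si](C)(C)C(C)(C)C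
F8 | step 4 | (1S,2S,6R)-3-methyl-6-(prop-1-en-2-yl)-1-[(triethylsilyl)oxymethyl]cyclohex-3-ene-1,2-diol | CC(=C)[C@H]1CC=C(C)[C@H](O)[C@@]1(O)CO[Si](CC)(CC)CC
F9 | step 4 | (1S,2S,6R)-3-methyl-6-(prop-1-en-2-yl)-1-[(triethylsilyl)oxymethyl]-2-{[2-(trimethylsilyl)ethoxy]methoxy}cyclohex-3-en-1-ol | CC(=C)[C@H]1CC=C(C)[C@H](OCOCC[Si](C)(C)C)[C@@]1(O)CO[Si](CC)(CC)CC
F10 | step 9 | C6 epimer of hydroxy ester 14 | O[C@H]2[C@H](CC(=O)OC)[C@@H](OCc1ccc(OC)cc1)C/C(C)=C\C/C=C(/C)[C@@H]2OCOCC[Si](C)(C)C
F11 | step 9 | hydroxy acid from F10 | O[C@H]2[C@H](CC(=O)O)[C@@H](OCc1ccc(OC)cc1)C/C(C)=C\C/C=C(/C)[C@@H]2OCOCC[Si](C)(C)C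
A1 | alternative 1 | ten-membered C5 ketone with cis-fused α-methylene lactone, C8 p-methoxybenzyl ether and C2 triethylsilyl ether | C=C1C(=O)O[C@@H]2[C@H]1[C@@H](OCc3ccc(OC)cc3)C/C(C)=C\[C@H](O[Si](CC)(CC)CC)/C=C(/C)C2=O
A2 | alternative 2 | ten-membered 1(10)Z,3Z-dien-2-one with E C7=C8 olefin and C5/C6 acetonide | CC1(C)O[C@@H]2/C=C/C/C(C)=C\C(=O)/C=C(/C)[C@@H]2O1
A3 | alternative 3 | ten-membered cis-fused α-methylene lactone with free C8 hydroxyl, C2 triethylsilyl ether and C5 tert-butyldimethylsilyl ether | C=C1C(=O)O[C@@H]2[C@H]1[C@@H](O)C/C(C)=C\[C@H](O[Si](CC)(CC)CC)/C=C(/C)[C@@H]2O[Si](C)(C)C(C)(C)C
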